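**Retrosynthetic overview**
1. The target comes from a 1,2-shift (α-ketol ring enlargement) of a 1-hydroxycyclopent-2-ene-1-carbaldehyde. The iPr-bearing ring carbon moves from the carbinol carbon to the formyl carbon. This makes the six-membered ring and sets C5, and the only free OH appears last, so no protecting groups are needed.
2. The hydroxy aldehyde comes from oxidation of a tertiary/primary diol. The diol comes from face-selective dihydroxylation of an exocyclic methylene, which is made from the cyclopentenone C=O.
3. The cis bis(tiglate) cyclopentenone comes from a double Mitsunobu reaction of tiglic acid with trans-4-hydroxy-2-(hydroxymethyl)-5-isopropylcyclopentenone, with inversion at the ring carbinol.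
4. That cyclopentenone comes from an enantioselective oxa-Piancatelli rearrangement of a 2-furyl carbinol, made from furan-3-ylmethanol and isobutyraldehyde.
5. Ring order: furan (bought), then cyclopentenone (step 2), then cyclohexenone (step 6).

Assumption: the sense of induction of the chiral acid in step 2 cannot be predicted, so the (R)-catalyst is written and its mirror image is used if it gives the (4S,5R)-enone. Throughout, tiglate/tigloyl means (E)-2-methylbut-2-enoate/-enoyl.

**Route**

Step 1
Reactants: 1 furan-3-ylmethanol; 2 isobutyraldehyde (2-methylpropanal)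
Product: 4 1-[3-(hydroxymethyl)furan-2-yl]-2-methylpropan-1-ol (racemic carbinol), via dilithio alkoxide 3 (not isolated)
Conditions: n-BuLi (2.2 equiv), DME, 0 °C; 2, −78 °C to rt; H2O
Reagents that add atoms: none
Why: Alkoxide-directed lithiation takes the furan C2–H (flanked by the ring O and CH2OLi) and the furyllithium adds 1,2 to the aldehyde; the new carbinol centre is left racemic because step 2 erases it.

Step 2
Reactants: 4 1-[3-(hydroxymethyl)furan-2-yl]-2-methylpropan-1-ol
Product: 5 (4R,5S)-4-hydroxy-2-(hydroxymethyl)-5-(propan-2-yl)cyclopent-2-en-1-one (OH and iPr trans)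
Conditions: (R)-3,3'-bis(2,4,6-triisopropylphenyl)-BINOL N-triflylphosphoramide (5 mol %), H2O (10 equiv), PhCF3, 50 °C
Reagents that add atoms: water, O
Why: Proposed new method: enantioselective oxa-Piancatelli rearrangement, in which the strong chiral Brønsted acid ionises the furyl carbinol, water adds at furan C5 and ring opening gives a 1,4-dihydroxypentadienyl cation that stays hydrogen-bonded through both OH groups to the chiral phosphoramide anion in the non-polar medium, so the anion biases the sense of the conrotatory 4π closure (the trans-4,5 relationship is inherent to conrotation, the absolute (4R,5S) sense comes from the counter-anion); the closest known reaction types are the racemic acid-catalysed oxa-Piancatelli rearrangement and the chiral phosphoric acid catalysed aza-Piancatelli rearrangement with anilines.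

Step 3
Reactants: 5 (4R,5S)-4-hydroxy-2-(hydroxymethyl)-5-(propan-2-yl)cyclopent-2-en-1-one; 6 tiglic acid ((E)-2-methylbut-2-enoic acid, 2.6 equiv)
Product: 7 [(3S,4S)-5-oxo-4-(propan-2-yl)-3-(tigloyloxy)cyclopent-1-en-1-yl]methyl tiglate (ring O-tiglate and iPr cis)
Conditions: PPh3 (2.6 equiv), DIAD (2.6 equiv), toluene, −10 °C to rt
Reagents that add atoms: none
Why: Double Mitsunobu esterification acylates the primary allylic OH and displaces the ring carbinol by SN2 with clean inversion (trans to cis O/iPr); the electron-poor enone disfavours SN1 and SN2' paths, and the acid-buffered medium limits E1cB loss of the activated oxygen.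

Step 4
Reactants: 7 [(3S,4S)-5-oxo-4-(propan-2-yl)-3-(tigloyloxy)cyclopent-1-en-1-yl]methyl tiglate
Product: 8 [(3S,4R)-5-methylidene-4-(propan-2-yl)-3-(tigloyloxy)cyclopent-1-en-1-yl]methyl tiglate
Conditions: CH2Br2/Zn/TiCl4 (pre-aged in THF, 3 equiv), CH2Cl2, 0 °C to rt
Reagents that add atoms: dibromomethane, BrCBr
Why: Lombardo–Takai methylenation is non-basic, so the β-acyloxy ketone neither epimerises nor eliminates, and it takes the ketone but not the conjugated esters; no stereocentre is touched (the C4 descriptor changes only through CIP priorities).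

Step 5
Reactants: 8 [(3S,4R)-5-methylidene-4-(propan-2-yl)-3-(tigloyloxy)cyclopent-1-en-1-yl]methyl tiglate
Product: 9 [(3S,4S,5R)-5-hydroxy-5-(hydroxymethyl)-4-(propan-2-yl)-3-(tigloyloxy)cyclopent-1-en-1-yl]methyl tiglate (tertiary OH trans to iPr and to the ring tiglate)
Conditions: OsO4 (2 mol %), NMO (1.2 equiv), acetone/H2O 9:1, 0 °C
Reagents that add atoms: N-methylmorpholine N-oxide, C[N+]1([O-])CCOCC1; water, O
Why: Catalytic OsO4 syn-dihydroxylation picks the most electron-rich and least hindered alkene (the exocyclic 1,1-disubstituted one, not the ring alkene or the tiglates) and attacks the face opposite to the cis iPr and O-tiglate groups, which places the tertiary OH trans to iPr (5R).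

Step 6
Reactants: 9 [(3S,4S,5R)-5-hydroxy-5-(hydroxymethyl)-4-(propan-2-yl)-3-(tigloyloxy)cyclopent-1-en-1-yl]methyl tiglate
Product: 11 target CNP0326914.1 [(3S,4R,5R)-5-hydroxy-6-oxo-4-(propan-2-yl)-3-(tigloyloxy)cyclohex-1-en-1-yl]methyl tiglate, via hydroxy aldehyde 10 (not isolated)
Conditions: 2-iodoxybenzoic acid (IBX, 1.3 equiv), DCE, 65 °C; filter; Sc(OTf)3 (10 mol %), 2,6-di-tert-butyl-4-methylpyridine (20 mol %), 4 Å MS, 0 °C to rt
Reagents that add atoms: none
Why: Proposed new method: oxidation-triggered, scandium-chelate-controlled α-ketol (acyloin) ring enlargement of a 1-(hydroxymethyl)cyclopent-2-en-1-ol, in which IBX takes only the primary alcohol to aldehyde 10 without glycol cleavage, Sc(OTf)3 ties the tertiary OH and the formyl O into a five-membered chelate with both C–O bonds syn-coplanar, and the ring bond from the carbinol carbon to C4 (iPr carbon) overlaps with π*(C=O) and shifts to the formyl carbon with retention at C4, so the former formyl O ends on the face that carried the tertiary OH (trans to iPr, which is 5R) and the carbinol carbon becomes the enone C=O; the driving force is the change from aldehyde to conjugated ketone plus relief of the crowded quaternary centre, the alkenyl carbon is a poor competitor because its π bond is depleted by three allylic C–O bonds, and if it does migrate the iso-acyloin can reach the same product with the same C5 configuration by a 1,2-hydride shift on the same chelate; the closest known reaction type is the Lewis acid promoted α-ketol rearrangement of tertiary α-hydroxy aldehydes and ketones (D-homoannulation of 17-hydroxy-20-oxo steroids), not yet shown for a cyclopentenyl carbinol with a competing alkenyl group or in tandem with the alcohol oxidation.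

**Compound list**
1 | furan-3-ylmethanol | OCc1ccoc1 | starting material
2 | isobutyraldehyde | CC(C)C=O | starting material
3 | lithium (2-lithiofuran-3-yl)methanolate | [Li]OCc1ccoc1[Li] | intermediate
4 | 1-[3-(hydroxymethyl)furan-2-yl]-2-methylpropan-1-ol (racemic) | CC(C)C(O)c1occc1CO | intermediate
5 | (4R,5S)-4-hydroxy-2-(hydroxymethyl)-5-(propan-2-yl)cyclopent-2-en-1-one | OCC1=C[C@@H](O)[C@H](C(C)C)C1=O | intermediate
6 | tiglic acid | C/C=C(\C)C(=O)O | starting material
7 | [(3S,4S)-5-oxo-4-(propan-2-yl)-3-(tigloyloxy)cyclopent-1-en-1-yl]methyl tiglate | C/C=C(\C)C(=O)OCC1=C[C@H](OC(=O)/C(C)=C/C)[C@H](C(C)C)C1=O | intermediate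
8 | [(3S,4R)-5-methylidene-4-(propan-2-yl)-3-(tigloyloxy)cyclopent-1-en-1-yl]methyl tiglate | C/C=C(\C)C(=O)OCC1=C[C@H](OC(=O)/C(C)=C/C)[C@H](C(C)C)C1=C | intermediate
9 | [(3S,4S,5R)-5-hydroxy-5-(hydroxymethyl)-4-(propan-2-yl)-3-(tigloyloxy)cyclopent-1-en-1-yl]methyl tiglate | C/C=C(\C)C(=O)OCC1=C[C@H](OC(=O)/C(C)=C/C)[C@H](C(C)C)[C@]1(O)CO | intermediate
10 | [(3S,4S,5R)-5-formyl-5-hydroxy-4-(propan-2-yl)-3-(tigloyloxy)cyclopent-1-en-1-yl]methyl tiglate | C/C=C(\C)C(=O)OCC1=C[C@H](OC(=O)/C(C)=C/C)[C@H](C(C)C)[C@]1(O)C=O | intermediate
11 | [(3S,4R,5R)-5-hydroxy-6-oxo-4-(propan-2-yl)-3-(tigloyloxy)cyclohex-1-en-1-yl]methyl tiglate (CNP0326914.1) | C/C=C(\C)C(=O)OCC1=C[C@H](OC(=O)/C(C)=C/C)[C@H](C(C)C)[C@@H](O)C1=O | target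

**Total step count:** 6. **Longest linear sequence:** 6 (1 to 11).

**Steps most likely to fail:** step 6, step 2 and step 3.

For step 6 there are three dangers.
- The alkenyl carbon may migrate and the reaction may stop at the iso-acyloin.
- An enediol may form and lose tiglic acid, which leads to aromatisation.
- IBX may over-oxidise the new secondary OH.

The fallback leaves the route at enone 7 and returns at target 11 with established reaction types only. Vinylmagnesium bromide/CeCl3 (THF, −78 °C) adds 1,2 to the ketone from the face opposite to iPr. The alkoxide is capped with TESOTf/2,6-lutidine to give the vinyl carbinol triethylsilyl ether F6. Lemieux–Johnson cleavage (OsO4 cat., NaIO4, 2,6-lutidine, dioxane/H2O), selective for the monosubstituted alkene, gives the α-siloxy aldehyde F7. F7 has the opposite configuration to 10 at the carbinol carbon. The known organoaluminium-promoted rearrangement of α-siloxy aldehydes (methylaluminium bis(4-bromo-2,6-di-tert-butylphenoxide), CH2Cl2, −78 to −20 °C) runs through an open, dipole-opposed transition state. From this epimer the shift of C4 therefore again puts the C5–O bond trans to iPr and gives the α-siloxy ketone F8. HF·pyridine (THF, 0 °C) then frees 11.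

For step 2 the danger is slow ionisation of an alkyl-substituted carbinol and low enantioselectivity when water is the nucleophile. The fallback leaves at 4 and returns at 5. The established racemic rearrangement (Dy(OTf)3 5 mol %, t-BuOH/H2O 5:1, 80 °C) gives the racemic trans-hydroxyenone F1. Lipase-catalysed kinetic resolution follows (Burkholderia cepacia lipase, vinyl acetate, MTBE, 30 °C). The lipase acetylates both primary hydroxyls. By the Kazlauskas rule, with the iPr-bearing carbon as the large group, it acetylates only the (4R)-configured secondary hydroxyl. This gives the (4R,5S)-diacetate F2 beside the (4S,5R)-monoacetate F3, which is removed by chromatography. Acid methanolysis of F2 (AcCl cat., MeOH, 0 °C) gives 5.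

For step 3 the danger is that SN2 attack next to the iPr group is slow, so the activated oxygen is lost by E1cB to a cyclopentadienone. The fallback leaves at 5 and returns at 7 by separating the two esterifications. Tigloyl chloride (1.0 equiv, 2,4,6-collidine, CH2Cl2, −78 °C) acylates only the primary alcohol to the mono-tiglate F4. MsCl/Et3N (CH2Cl2, −40 °C) gives the secondary mesylate F5. Caesium tiglate (from 6 and Cs2CO3) with 18-crown-6 in toluene then displaces the sulfonate with inversion (caesium carboxylate inversion) to give 7.

**Further compounds**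
F1 | step 2 | racemic trans-4-hydroxy-2-(hydroxymethyl)-5-(propan-2-yl)cyclopent-2-en-1-one | OCC1=C[C@@H](O)[C@H](C(C)C)C1=O.OCC1=C[C@H](O)[C@@H](C(C)C)C1=O
F2 | step 2 | [(3R,4S)-3-acetoxy-5-oxo-4-(propan-2-yl)cyclopent-1-en-1-yl]methyl acetate, the (4R,5S)-series diacetate | CC(=O)OCC1=C[C@@H](OC(C)=O)[C@H](C(C)C)C1=O
F3 | step 2 | [(3S,4R)-3-hydroxy-5-oxo-4-(propan-2-yl)cyclopent-1-en-1-yl]methyl acetate, the (4S,5R)-series monoacetate | CC(=O)OCC1=C[C@H](O)[C@@H](C(C)C)C1=O
F4 | step 3 | [(3R,4S)-3-hydroxy-5-oxo-4-(propan-2-yl)cyclopent-1-en-1-yl]methyl tiglate (OH trans to iPr) | C/C=C(\C)C(=O)OCC1=C[C@@H](O)[C@H](C(C)C)C1=O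
F5 | step 3 | [(3R,4S)-3-(methanesulfonyloxy)-5-oxo-4-(propan-2-yl)cyclopent-1-en-1-yl]methyl tiglate (OMs trans to iPr) | C/C=C(\C)C(=O)OCC1=C[C@@H](OS(C)(=O)=O)[C@H](C(C)C)C1=O
F6 | step 6 | bis(tiglate) of the 5-ethenyl-5-(triethylsilyloxy)cyclopentene (vinyl trans to iPr, OTES cis to iPr) | C/C=C(\C)C(=O)OCC1=C[C@H](OC(=O)/C(C)=C/C)[C@H](C(C)C)[C@@]1(O[Si](CC)(CC)CC)C=C
F7 | step 6 | bis(tiglate) of the 5-formyl-5-(triethylsilyloxy)cyclopentene (CHO trans to iPr, OTES cis to iPr) | C/C=C(\C)C(=O)OCC1=C[C@H](OC(=O)/C(C)=C/C)[C@H](C(C)C)[C@@]1(O[Si](CC)(CC)CC)C=O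
F8 | step 6 | 5-O-triethylsilyl ether of target 11 (OTES trans to iPr) | C/C=C(\C)C(=O)OCC1=C[C@H](OC(=O)/C(C)=C/C)[C@H](C(C)C)[C@@H](O[Si](CC)(CC)CC)C1=O
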